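## The problem

The target (17) consists of two 3-aryl-1-(2,4-dihydroxyphenyl)propan-1-one chains whose aryl ends, the para-disubstituted ring B and the 3-hydroxylated ring C, are joined through one diaryl ether oxygen. It has no stereocentre and no fused ring, so the task is one of regiochemistry and functional-group handling. Three things have to be built: the diaryl ether C–O bond that sits next to the ring C oxygen, the two aryl ketone C–C bonds, and the 1-acyl-2,4-dioxygenated pattern of rings A and D. The five free phenols make the final compound sensitive to base, air and strong electrophiles, so they should stay masked until the last step. The ketone chains are enolisable, and ring C is electron-rich enough that its C6 could be acylated intramolecularly under strong acid. The two halves differ only in the ring C hydroxyl, which invites working on both ends at once from one core. What makes the key step possible is that in rings A and D the ketone carbon sits on C1 and a hydroxyl on the adjacent C2, which is exactly the acyl and oxygen pair that a carboxylic acid hands to an aryne when the aryne inserts into its C–O bond, while C6 carries only hydrogen and can therefore hold a removable substituent that steers the insertion.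

## Retrosynthesis

**17 to 16.** The three O–CH3 bonds are cut last. Methyl ethers survive every earlier condition (fluoride, aryne, hydrogenation, organolithium). The ring C methyl arrives with vanillin 1 and the ring A and ring D methyls with phenol 8, so none costs a protection step. One Lewis acid treatment of trimethyl ether 16 should release all phenols of 17.

**16 to 15.** A chlorine is added at C6 of rings A and D. It is not part of the target and serves only to direct the key step. As an aryl chloride ortho to a ketone it should come off by hydrogenolysis from 15. Chlorine is preferred to bromine because bromine would not survive the lithiation used to make 13 and would leave more readily from the carbanion formed next to it in the key step. Fluorine could not be removed afterwards.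

**15 to 7 and two molecules of 13 (through aryne 14).** This is the key cut: on each of rings A and D the C1–C(=O) bond and the C2–O bond are broken together. A Friedel–Crafts cut would break only C1–C(=O) and would need strong acid, under which the propanoic acid chain on ring C can close onto C6 to an indanone. An aldol cut at the chain would need a preformed acylresorcinol and would pass through 2'-hydroxychalcones, which isomerise to flavanones. In the aryne cut the carboxylic acid supplies both the acyl carbon and the phenol oxygen, and the conditions are basic, so ring C is left alone. Diacid 7 lacks both resorcinol rings and ends in two identical acid groups, which is a large simplification. The forward step must make both acid groups insert, and each aryne 14 must be attacked at the carbon remote from chlorine.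

**7 to 6 to 3 and 4.** The two saturated chains are traced to the bis-cinnamic acid 6 and then cut at both Cα=Cβ bonds. Dialdehyde 3 and two molecules of malonic acid 4 should give 6 by a double condensation with decarboxylation, and hydrogenation should give 7. Both chains grow in the same operations.

**3 to 1 and 2.** The diaryl ether C–O bond is cut on the ring B side. The para-formyl group of 4-fluorobenzaldehyde 2 activates fluoride displacement, and vanillin 1 brings ring C with its oxygen pattern and the second aldehyde already in place.

**13 to 10 to 9 to 8.** The C–Si and O–S bonds of silyl triflate 13 are traced to silyl ether 10 by bromine–lithium exchange, O-to-C silyl shift and sulfonylation. Ether 10 comes from bromophenol 9, and 9 from commercial 2-chloro-4-methoxyphenol 8 by bromination at the only free position ortho to the hydroxyl.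

## Roads not taken

Alternative 1: Ring B is cut at two C–C bonds and built from methyl coumalate A2 and the ethynyl ether A3 of the acetal-protected ring C phenol. In the forward step A2 adds across the triple bond of A3 and the lactone bridge is extruded, giving benzoate A1 with the ether oxygen already on the new ring.
- Merits: the regiochemistry follows from polarity, since the terminal alkyne carbon attacks C6 of A2. No metal is needed. The two ends of A1 are differentiated as ester and acetal.
- Weak points: the differentiation is wasted here because both ends must become the same chain. A3 is a labile aryl ynol ether that needs a two-step O-ethynylation of protected vanillin 1 under strong base. A1 must still be reduced and unmasked to reach dialdehyde 3.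
- Comparison: the cycloaddition is spent on a benzene ring that 2 supplies in one substitution step, and rings A and D remain unaddressed. The alternative would be the better choice if the two acylresorcinol ends had to differ. Against that, the chosen plan reaches 3 in one step and uses its key step on the rings that cannot be bought in the right form.

Alternative 2: Ring C is cut at two C–C bonds and built from 3-aryloxyfuran A5, which carries ring B, and methyl propiolate A6. The cycloadduct is opened by mild acid so that the furan oxygen becomes the C3 hydroxyl of hydroxybenzoate A4.
- Merits: the polarity is matched, since C2 of the furan bonds to the terminal alkyne carbon. The aryloxy group should direct the bridge opening. The ring C hydroxyl emerges free, so no ether has to be cleaved there.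
- Weak points: A5 requires a difficult C–O coupling at the 3-position of a furan. An aryloxy group activates the furan less than an alkoxy group, and furan cycloadditions are reversible. If the bridge opens the other way, a regioisomeric phenol results.
- Comparison: like alternative 1 it ends at an ester and acetal pair that must be converted to the dialdehyde level, and it leaves rings A and D unmade. Its free C3 hydroxyl is a real advantage. The chosen plan offsets it by taking ring C from 1 and removing its methyl group in the same final operation as the other two.

Alternative 3: Rings A and D are each cut at C1–C2 and C5–C6 and built by a double cycloaddition of the bis(silyloxy) diene A9 to the two terminal ynone ends of bis-ynone A8. Loss of the methoxy group and desilylation give A7, the ring C methyl ether of the target.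
- Merits: it works in both directions at once, as the chosen plan does. The phenols appear free, no traceless halogen is needed, and one ether cleavage finishes the synthesis. With A8 available from diacid 7 in two steps, the total count would be about seven steps against nine. On count and on end-game this road is the better one.
- Weak points: 7 has to be turned into a bis(terminal ynone), which is a sensitive Michael acceptor. A9 is moisture-sensitive and can stop at open-chain conjugate adducts or lose silyl groups before ring closure. Both ends must cyclise and aromatise.
- Comparison: the chosen plan uses 7 as it is, relies on the bench-stable reagent 13 and on the well-established directing effect of a halogen next to an aryne. Its two three-step branches run in parallel, so its longest linear sequence is six steps against seven.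

Key step: step 7

Assumption: rings A and D are the two 2,4-dihydroxyphenyl ketone rings, numbered with the carbonyl-bearing carbon as C1; ring B is the para-disubstituted ring and ring C the 3-hydroxylated ring; the cesium carboxylates of 7 formed in the flask in step 7 are treated as the acid itself.

## Route

Step 1
Reactants: 1 vanillin (4-hydroxy-3-methoxybenzaldehyde); 2 4-fluorobenzaldehyde
Product: 3 4-(4-formylphenoxy)-3-methoxybenzaldehyde
Conditions: K2CO3, DMF, 120 °C
Reagents that add atoms: none
Why: Nucleophilic aromatic substitution (SNAr); the para-formyl group activates displacement of fluoride by the phenoxide of 1, a routine diaryl ether synthesis that leaves both aldehydes untouched.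

Step 2
Reactants: 3 4-(4-formylphenoxy)-3-methoxybenzaldehyde; 4 malonic acid (two molecules enter the product)
Product: 6 (2E)-3-(4-{4-[(E)-2-carboxyethenyl]-2-methoxyphenoxy}phenyl)prop-2-enoic acid, via bis(arylidenemalonic acid) 5 (not isolated)
Conditions: 4 (4 equiv), pyridine, piperidine (cat.), 100 °C
Reagents that add atoms: none
Why: Double Knoevenagel–Doebner condensation; each of the two aldehyde groups of 3 condenses with one molecule of malonic acid, and each arylidenemalonic acid unit of 5 loses one CO2 in hot pyridine to give the E-cinnamic acid (the geometry is erased in step 3).

Step 3
Reactants: 6 (2E)-3-(4-{4-[(E)-2-carboxyethenyl]-2-methoxyphenoxy}phenyl)prop-2-enoic acid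
Product: 7 3-{4-[4-(2-carboxyethyl)-2-methoxyphenoxy]phenyl}propanoic acid
Conditions: H2 (1 atm), 10% Pd/C, THF–MeOH, rt
Reagents that add atoms: none
Why: Catalytic hydrogenation of the two conjugated C=C bonds; the diaryl ether, the aryl methyl ether and the acids are inert under these conditions.

Step 4
Reactants: 8 2-chloro-4-methoxyphenol
Product: 9 2-bromo-6-chloro-4-methoxyphenol
Conditions: NBS, i-Pr2NH (cat.), CH2Cl2, 0 °C
Reagents that add atoms: N-bromosuccinimide, O=C1CCC(=O)N1Br
Why: Electrophilic aromatic bromination; the hydroxyl outranks the methoxy group as director, its para position is blocked and one ortho position holds chlorine, so bromine should enter C6, and the amine-catalysed NBS protocol is ortho-selective for phenols.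

Step 5
Reactants: 9 2-bromo-6-chloro-4-methoxyphenol
Product: 10 (2-bromo-6-chloro-4-methoxyphenoxy)trimethylsilane
Conditions: (Me3Si)2NH, THF, reflux; volatiles removed in vacuo
Reagents that add atoms: hexamethyldisilazane, C[Si](C)(C)N[Si](C)(C)C
Why: O-silylation of a phenol with hexamethyldisilazane; ammonia is the only by-product and the crude silyl ether is used after evaporation.

Step 6
Reactants: 10 (2-bromo-6-chloro-4-methoxyphenoxy)trimethylsilane
Product: 13 2-chloro-4-methoxy-6-(trimethylsilyl)phenyl trifluoromethanesulfonate, via aryllithium 11 (not isolated), via lithium phenoxide 12 (not isolated)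
Conditions: n-BuLi, THF, −100 → −80 °C; then Tf2O, −100 → −80 °C
Reagents that add atoms: trifluoromethanesulfonic anhydride, O=S(=O)(OS(=O)(=O)C(F)(F)F)C(F)(F)F
Why: Bromine–lithium exchange (much faster than any reaction at C–Cl) gives 11, which undergoes the anionic 1,3 O-to-C silyl shift (retro-Brook rearrangement) to phenoxide 12; O-sulfonylation with Tf2O then gives the ortho-silylaryl triflate, the standard one-flask route to such aryne precursors.

Step 7
Reactants: 7 3-{4-[4-(2-carboxyethyl)-2-methoxyphenoxy]phenyl}propanoic acid; 13 2-chloro-4-methoxy-6-(trimethylsilyl)phenyl trifluoromethanesulfonate (two molecules enter the product)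
Product: 15 1-(2-chloro-6-hydroxy-4-methoxyphenyl)-3-(4-{4-[3-(2-chloro-6-hydroxy-4-methoxyphenyl)-3-oxopropyl]-2-methoxyphenoxy}phenyl)propan-1-one, via 3-chloro-5-methoxybenzyne 14 (not isolated)
Conditions: 13 (3 equiv), CsF (8 equiv), THF, 125 °C, sealed tube
Reagents that add atoms: none
Why: This is fluoride-induced aryne generation followed by aryne insertion into the carboxylic C–O bond, a known way to ortho-hydroxyaryl ketones, here applied at both acid groups of 7. Fluoride removes the silyl group of 13 and triflate leaves to give aryne 14, while the acid groups are present as cesium carboxylates. Each carboxylate oxygen adds to the aryne carbon remote from chlorine, which becomes C2, and the aryl carbanion left at C1 next to chlorine attacks the carbonyl of the aryl ester just formed through a four-membered transition state. The strained alkoxide then opens by C–O cleavage to the ortho-acyl phenoxide, a net 1,3 O-to-C acyl shift, and work-up protonates it. No ring is closed and no stereocentre is formed. The selectivity needed is the site of attack on the unsymmetrical aryne: the chlorine beside the triple bond distorts it so that the remote carbon is the more electrophilic one and stabilises the developing carbanion inductively, which should outweigh the weaker opposing pull of the methoxy group further away. The outcome places OH on C2, the acyl group on C1, chlorine on C6 and the methoxy group on C4 of rings A and D. The high temperature favours acyl transfer over protonation of the carbanion, and the limited excess of 13 keeps O-arylation of the product phenoxide in check.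

Step 8
Reactants: 15 6,6'-dichloro derivative of the target's trimethyl ether
Product: 16 1-(2-hydroxy-4-methoxyphenyl)-3-(4-{4-[3-(2-hydroxy-4-methoxyphenyl)-3-oxopropyl]-2-methoxyphenoxy}phenyl)propan-1-one
Conditions: H2 (1 atm), 10% Pd/C, Et3N, EtOAc–MeOH, rt
Reagents that add atoms: none
Why: Heterogeneous palladium-catalysed hydrodechlorination of aryl chlorides activated by the ortho-acyl group; Et3N takes up the HCl and tempers the catalyst, so the hydrogen-bonded, electron-rich aryl ketones and the diaryl ether should survive.

Step 9
Reactants: 16 trimethyl ether of the target
Product: 17 1-(2,4-dihydroxyphenyl)-3-(4-{4-[3-(2,4-dihydroxyphenyl)-3-oxopropyl]-2-hydroxyphenoxy}phenyl)propan-1-one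
Conditions: BBr3, CH2Cl2, −78 °C → rt; then H2O
Reagents that add atoms: none
Why: Lewis acid cleavage of aryl methyl ethers with BBr3; all three methyl groups are removed as bromomethane while the diaryl ether and the ketones persist, and hydrolysis of the aryl borates releases 17.

## Compound list

1 | vanillin (4-hydroxy-3-methoxybenzaldehyde) | COc1cc(C=O)ccc1O | starting material
2 | 4-fluorobenzaldehyde | O=Cc1ccc(F)cc1 | starting material
3 | 4-(4-formylphenoxy)-3-methoxybenzaldehyde | COc1cc(C=O)ccc1Oc1ccc(C=O)cc1 | intermediate
4 | malonic acid | OC(=O)CC(O)=O | starting material
5 | 2-({4-[4-(2,2-dicarboxyethenyl)-2-methoxyphenoxy]phenyl}methylidene)propanedioic acid (bis(arylidenemalonic acid), not isolated) | COc1cc(C=C(C(O)=O)C(O)=O)ccc1Oc1ccc(C=C(C(O)=O)C(O)=O)cc1 | intermediate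
6 | (2E)-3-(4-{4-[(E)-2-carboxyethenyl]-2-methoxyphenoxy}phenyl)prop-2-enoic acid | COc1cc(/C=C/C(O)=O)ccc1Oc1ccc(/C=C/C(O)=O)cc1 | intermediate
7 | 3-{4-[4-(2-carboxyethyl)-2-methoxyphenoxy]phenyl}propanoic acid | COc1cc(CCC(O)=O)ccc1Oc1ccc(CCC(O)=O)cc1 | intermediate
8 | 2-chloro-4-methoxyphenol | COc1ccc(O)c(Cl)c1 | starting material
9 | 2-bromo-6-chloro-4-methoxyphenol | COc1cc(Cl)c(O)c(Br)c1 | intermediate
10 | (2-bromo-6-chloro-4-methoxyphenoxy)trimethylsilane | COc1cc(Cl)c(O[Si](C)(C)C)c(Br)c1 | intermediate
11 | [3-chloro-5-methoxy-2-(trimethylsilyloxy)phenyl]lithium (not isolated) | COc1cc(Cl)c(O[Si](C)(C)C)c([Li])c1 | intermediate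
12 | lithium 2-chloro-4-methoxy-6-(trimethylsilyl)phenoxide (not isolated) | COc1cc(Cl)c([O-])c([Si](C)(C)C)c1.[Li+] | intermediate
13 | 2-chloro-4-methoxy-6-(trimethylsilyl)phenyl trifluoromethanesulfonate | COc1cc(Cl)c(OS(=O)(=O)C(F)(F)F)c([Si](C)(C)C)c1 | intermediate
14 | 3-chloro-5-methoxybenzyne (not isolated) | COC1=CC#CC(Cl)=C1 | intermediate
15 | 6,6'-dichloro derivative of the target's trimethyl ether | COc1cc(O)c(C(=O)CCc2ccc(Oc3ccc(CCC(=O)c4c(O)cc(OC)cc4Cl)cc3OC)cc2)c(Cl)c1 | intermediate
16 | trimethyl ether of the target | COc1ccc(C(=O)CCc2ccc(Oc3ccc(CCC(=O)c4ccc(OC)cc4O)cc3OC)cc2)c(O)c1 | intermediate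
17 | 1-(2,4-dihydroxyphenyl)-3-(4-{4-[3-(2,4-dihydroxyphenyl)-3-oxopropyl]-2-hydroxyphenoxy}phenyl)propan-1-one | O=C(CCc1ccc(Oc2ccc(CCC(=O)c3ccc(O)cc3O)cc2O)cc1)c1ccc(O)cc1O | target

## Step count and risks

Total: 9 steps. Longest linear sequence: 6 steps (steps 1, 2, 3, 7, 8, 9; the branch through steps 4, 5, 6 is equally long).

**Step 7 (key step).**
- What may go wrong: protonation of the C1 carbanion before acyl transfer, which stops the sequence at the aryl ester; insertion at only one of the two acid ends; further O-arylation of the product phenoxide by surplus aryne; loss of chloride from the ortho-chloroaryl carbanion; leakage of the regiochemistry if the methoxy group weakens the chlorine effect more than expected.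
- Fallback: setting out from diacid 7, both acid groups would be converted (1,1'-carbonyldiimidazole, then N,O-dimethylhydroxylamine hydrochloride) into the bis(N-methoxy-N-methylamide) F1. Addition of commercial 2,4-dimethoxyphenylmagnesium bromide in THF would give the target's pentamethyl ether F2 through the stable magnesium chelates. BBr3 would then cleave all five methyl ethers and bring the work back to the route at 17. This makes the C1–C(=O) bonds from a preformed aryl nucleophile in place of the aryne.

**Step 8.**
- What may go wrong: hydrogenation of the aryl ketone carbonyl groups alongside C–Cl cleavage, or incomplete removal of the second chlorine.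
- Fallback: setting out from 15, the order of the last two operations is reversed. BBr3 is applied first to give the target's 6,6'-dichloro derivative F3. Hydrogenolysis of F3 over Pd/C in methanol with excess Et3N, where each ketone is masked as the vinylogous carboxylate of its para-phenoxide and is not reducible, then removes the chlorines and rejoins the route at 17.

**Step 6.**
- What may go wrong: quenching of aryllithium 11 before the silyl shift, its alkylation by the 1-bromobutane formed, or incomplete sulfonylation of the hindered phenoxide 12 at low temperature in THF.
- Fallback: setting out from 10, the cascade is split into two separate bond-forming stages. After exchange and silyl shift the mixture is quenched with aqueous NH4Cl and 2-chloro-4-methoxy-6-(trimethylsilyl)phenol F4 is isolated and purified. F4 is then sulfonylated in a separate operation with N-phenylbis(trifluoromethanesulfonimide) and an amine base in CH2Cl2, which rejoins the route at 13.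

**Step 4.**
- What may go wrong: bromination ortho to the methoxy group, double bromination, or oxidation of the hydroquinone monoether by the brominating agent.
- Fallback: the order in which the halogens are introduced is reversed. In place of 8, the sequence sets out from commercial 2-bromo-4-methoxyphenol F5; ortho-chlorination with SO2Cl2 and a catalytic secondary amine in toluene places chlorine at the remaining position ortho to the hydroxyl and rejoins the route at 9.

## Further compounds

F1 | step 7 | N-methoxy-3-[4-(2-methoxy-4-{3-[methoxy(methyl)amino]-3-oxopropyl}phenoxy)phenyl]-N-methylpropanamide | COc1cc(CCC(=O)N(C)OC)ccc1Oc1ccc(CCC(=O)N(C)OC)cc1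
F2 | step 7 | 1-(2,4-dimethoxyphenyl)-3-(4-{4-[3-(2,4-dimethoxyphenyl)-3-oxopropyl]-2-methoxyphenoxy}phenyl)propan-1-one | COc1ccc(C(=O)CCc2ccc(Oc3ccc(CCC(=O)c4ccc(OC)cc4OC)cc3OC)cc2)c(OC)c1
F3 | step 8 | 1-(2-chloro-4,6-dihydroxyphenyl)-3-(4-{4-[3-(2-chloro-4,6-dihydroxyphenyl)-3-oxopropyl]-2-hydroxyphenoxy}phenyl)propan-1-one | O=C(CCc1ccc(Oc2ccc(CCC(=O)c3c(O)cc(O)cc3Cl)cc2O)cc1)c1c(O)cc(O)cc1Cl
F4 | step 6 | 2-chloro-4-methoxy-6-(trimethylsilyl)phenol | COc1cc(Cl)c(O)c([Si](C)(C)C)c1
F5 | step 4 | 2-bromo-4-methoxyphenol | COc1ccc(O)c(Br)c1
A1 | alternative 1 | methyl 4-[4-(1,3-dioxolan-2-yl)-2-methoxyphenoxy]benzoate | COC(=O)c1ccc(Oc2ccc(C3OCCO3)cc2OC)cc1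
A2 | alternative 1 | methyl coumalate (methyl 2-oxo-2H-pyran-5-carboxylate) | COC(=O)C1=COC(=O)C=C1
A3 | alternative 1 | 2-[4-(ethynyloxy)-3-methoxyphenyl]-1,3-dioxolane | COc1cc(C2OCCO2)ccc1OC#C
A4 | alternative 2 | methyl 4-[4-(1,3-dioxolan-2-yl)phenoxy]-3-hydroxybenzoate | COC(=O)c1ccc(Oc2ccc(C3OCCO3)cc2)c(O)c1
A5 | alternative 2 | 2-[4-(furan-3-yloxy)phenyl]-1,3-dioxolane | c1cc(Oc2ccc(C3OCCO3)cc2)co1
A6 | alternative 2 | methyl propiolate | COC(=O)C#C
A7 | alternative 3 | 1-(2,4-dihydroxyphenyl)-3-(4-{4-[3-(2,4-dihydroxyphenyl)-3-oxopropyl]-2-methoxyphenoxy}phenyl)propan-1-one | COc1cc(CCC(=O)c2ccc(O)cc2O)ccc1Oc1ccc(CCC(=O)c2ccc(O)cc2O)cc1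
A8 | alternative 3 | 5-{4-[2-methoxy-4-(3-oxopent-4-yn-1-yl)phenoxy]phenyl}pent-1-yn-3-one | COc1cc(CCC(=O)C#C)ccc1Oc1ccc(CCC(=O)C#C)cc1
A9 | alternative 3 | 1-methoxy-1,3-bis(trimethylsilyloxy)buta-1,3-diene | COC(O[Si](C)(C)C)=CC(=C)O[Si](C)(C)C
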